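## Retrosynthetic overview
1. Celastolide (a 2,3-seco-friedelane, numbered as in friedelane/oleanane) arises from a radical-polar [3+2] annulation of 2-bromopropionic acid onto the cyclic enol ether C5=C24. This sets C5, C4 and C24 and closes the γ-lactone and acetal.
2. The enol ether comes from a lactol, which comes from the δ-lactone 20. Lactone 20 is made by a key HAT-initiated radical cascade that closes ring C (C14–C8) and then ring B (C9–C10), with polarity-matched Giese termination on an unsaturated δ-lactone.
3. The cascade precursor is made by cross-metathesis of the D/E-ring diene 13 with an RCM-derived 3-butenyl dihydropyranone 18.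
4. Ring E comes from a Diels–Alder reaction (isoprene + methacrolein). Ring D comes from a Robinson annulation with ethyl vinyl ketone, followed by cis-hydrogenation and C13 alkylation.
5. Ring order: E, D, A′ (δ-lactone, by RCM), C and B (one radical cascade), and finally the γ-lactone/acetal.

Assumption: C4 is α to the lactone C=O and epimerizable, so racemic 2-bromopropionic acid is used and the exo-methyl isomer is taken as the thermodynamic product.

## Route

**Step 1**
Reactants: 1 isoprene; 2 methacrolein
Product: 3 (R)-1,4-dimethylcyclohex-3-ene-1-carbaldehyde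
Conditions: cationic chiral oxazaborolidinium catalyst (20 mol%), CH2Cl2, −78 °C
Reagents that add atoms: none
Why: A catalyst-controlled Diels–Alder reaction with "para" regiochemistry forms ring E and sets the quaternary C20 (Me up, CHO down).

**Step 2**
Reactants: 3
Product: 4 (R)-1,4-dimethylcyclohex-3-ene-1-carboxylic acid
Conditions: NaClO2, NaH2PO4, 2-methyl-2-butene, tBuOH/H2O, rt
Reagents that add atoms: NaClO2 (O=Cl[O-].[Na+])
Why: Pinnick oxidation; the alkene scavenger protects the trisubstituted olefin, and C20 is untouched.

**Step 3**
Reactants: 4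
Product: 5 tert-butyl (R)-1,4-dimethylcyclohex-3-ene-1-carboxylate
Conditions: Boc2O, DMAP, tBuOH, rt
Reagents that add atoms: tert-butanol (CC(C)(C)O)
Why: The tert-butyl ester is stable to base, H2 and radical conditions and is removable at the end without touching the acetal lactone.

**Step 4**
Reactants: 5
Product: 6 tert-butyl 3-hydroxy-1,4-dimethylcyclohexane-1-carboxylate (C3/C4 diastereomer mixture)
Conditions: BH3·SMe2, THF, 0 °C; then H2O2, NaOH
Reagents that add atoms: hydrogen peroxide (OO)
Why: Hydroboration–oxidation places boron on the less substituted C18, and the hindered tert-butyl ester survives; the transient C17/C18 stereocentres are erased in step 5.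

**Step 5**
Reactants: 6
Product: 7 tert-butyl (1R)-1,4-dimethyl-3-oxocyclohexane-1-carboxylate (C4 epimeric)
Conditions: DMP, NaHCO3, CH2Cl2, rt
Reagents that add atoms: none
Why: Dess–Martin oxidation; the C4 stereocentre is epimerizable and is destroyed in step 6.

**Step 6**
Reactants: 7; 8 ethyl vinyl ketone
Product: 9 tert-butyl 1,4a,7-trimethyl-2-oxo-2,3,4,4a,5,6,7,8-octahydronaphthalene-7-carboxylate (4a-Me and 7-Me cis)
Conditions: 8 (1.5 equiv), NaOEt, EtOH, 0 → 80 °C
Reagents that add atoms: none
Why: Robinson annulation: the thermodynamic enolate at C17 (the other α-CH2 is neopentyl) adds to the vinyl ketone and aldol condensation closes ring D, forming C17 quaternary with the C13-methyl already in place. C17 forms with modest diastereoselectivity relative to C20 and the desired C17/C20 diastereomer (Me28 and Me30 cis) is separated.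

**Step 7**
Reactants: 9
Product: 10 cis-fused decalone (C18-H cis to the C17-Me; C13 epimeric)
Conditions: H2 (1 atm), 10% Pd/C, EtOH, trace KOH, rt
Reagents that add atoms: none
Why: Pd-catalysed hydrogenation of angularly methylated enones delivers H to C18 syn to the angular methyl, as in steroidal Δ4-3-ketone → 5β-H reduction. This sets the cis D/E fusion (H18 and Me28 both β).

**Step 8**
Reactants: 10; 11 4-bromo-2-methyl-1-butene
Product: 12 tert-butyl 1-methyl-1-(3-methylbut-3-en-1-yl)-ketone 12 (D/E-ring ketone with quaternary C13)
Conditions: KOtBu, tBuOH/THF, then 11 and NaI (cat.), 60 °C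
Reagents that add atoms: none
Why: The thermodynamic, tetrasubstituted C13=C14 enolate is alkylated on its convex β-face, anti to ring E, which folds under the α-face of ring D in the cis-fused system. This places the chain β and Me27 α, and the C13 epimers of 10 converge through the enolate.

**Step 9**
Reactants: 12
Product: 13 exocyclic methylene diene (C14=CH2 and isopropenyl terminus)
Conditions: Ph3P+CH3 Br−, KOtBu, PhMe, 80 °C
Reagents that add atoms: methylenetriphenylphosphorane (C=P(c1ccccc1)(c1ccccc1)c1ccccc1)
Why: Wittig methylenation of the hindered C14 ketone gives the 1,1-disubstituted alkene needed as the HAT initiator in step 14.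

**Step 10**
Reactants: 14 hex-5-enoic acid; 15 but-3-en-1-ol
Product: 16 but-3-en-1-yl hex-5-enoate
Conditions: DCC, DMAP, CH2Cl2, 0 °C → rt
Reagents that add atoms: none
Why: Steglich esterification.

**Step 11**
Reactants: 16
Product: 17 but-3-en-1-yl 2-methylenehex-5-enoate
Conditions: LDA, THF, −78 °C; CH2=NMe2+ I−; then MeI, DBU
Reagents that add atoms: Eschenmoser's salt (C=[N+](C)C)
Why: One-pot Mannich/quaternization/elimination α-methylenation; the isolated alkenes are untouched.

**Step 12**
Reactants: 17
Product: 18 3-(but-3-en-1-yl)-5,6-dihydro-2H-pyran-2-one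
Conditions: Grubbs II (5 mol%), CH2Cl2 (5 mM), 40 °C
Reagents that add atoms: none
Why: Ring-closing metathesis is selective for the six-membered lactone (the alternatives would be cyclobutene or nine-membered rings) and loses ethylene.

**Step 13**
Reactants: 13; 18 (3 equiv)
Product: 19 cascade precursor (E-trisubstituted C8=C9 alkene linking the D/E-ring diene to the pyranone)
Conditions: Hoveyda–Grubbs II (10 mol%), CH2Cl2, 40 °C
Reagents that add atoms: none
Why: Cross-metathesis of the accessible isopropenyl terminus (the neopentyl C14 methylene is inert) with the terminal olefin 18 gives the thermodynamically favoured E-trisubstituted alkene (C7 and C11 trans), which is required for the chair transition state.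

**Step 14**
Reactants: 19
Product: 20 pentacyclic δ-lactone with C14, C8, C9 and C10 set (C5-H epimeric)
Conditions: Fe(acac)3, PhSiH3, EtOH, 60 °C
Reagents that add atoms: none
Why: Proposed new method: Fe–H HAT to the 1,1-disubstituted C14 methylene gives the tertiary C14 radical (C26 becomes CH3). A chair-like 6-endo closure onto C8 of the E-alkene forms ring C, giving trans C/D and B/C fusion and the tertiary C9 radical (Me25 β). That radical then undergoes a polarity-matched 6-endo Giese addition to C10, the β-carbon of the unsaturated lactone, forming ring B. The ring-embedded Z-alkene puts C1 equatorial and H10 axial (α, anti to Me25). The α-carbonyl radical at C5 is reduced and protonated (C5 configuration is discarded in step 16). The closest known chemistry is HAT-initiated radical polyene cyclization (Ti(III) epoxypolyene cascades) with an Fe-HAT Giese terminus.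

**Step 15**
Reactants: 20
Product: 21 lactol (C24-OH)
Conditions: DIBAL-H (1.1 equiv), CH2Cl2, −78 °C
Reagents that add atoms: none
Why: At −78 °C the lactone is reduced to the lactol while the hindered tert-butyl ester survives; the lactol is an anomeric mixture.

**Step 16**
Reactants: 21
Product: 22 cyclic enol ether (C24=C5)
Conditions: PPTS (cat.), PhMe, 4 Å MS, 80 °C
Reagents that add atoms: none
Why: Acid-catalysed dehydration through the oxocarbenium ion can lose only the C5-H, so the enol ether forms regiospecifically and C5 becomes sp2.

**Step 17**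
Reactants: 22; 23 2-bromopropionic acid
Product: 24 tert-butyl ester of celastolide
Conditions: fac-Ir(ppy)3 (1 mol%), 23 (3 equiv), 2,6-lutidine, MeCN, blue LEDs, rt
Reagents that add atoms: none (the acid is numbered reactant 23)
Why: Proposed new method: photoreduction of the C–Br bond gives an electrophilic α-carboxy radical that adds to the nucleophilic C5 of the enol ether from the α-face, anti to axial Me25, forming the quaternary C5–C4 bond. Ir(IV) oxidises the resulting α-oxy radical at C24 to an oxocarbenium ion, and the tethered carboxylate closes onto the same face to give the cis-fused γ-lactone acetal (O-lactone α, H24 β). The exo-methyl at C4 is set in the addition and can be equilibrated with DBU. The closest known reactions are the Heiba–Dessau Mn(III) γ-lactone annulation and photoredox bromomalonate/alkene lactonization.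

**Step 18**
Reactants: 24
Product: 25 celastolide
Conditions: TFA, CH2Cl2, 0 °C
Reagents that add atoms: none
Why: Acidolysis of the tert-butyl ester releases the C29 acid; no stereocentre is affected.

Checks: the formula of each intermediate follows from the previous one and 25 is C30H46O5. The 11 stereocentres of the target are set in steps 1 (C20), 6 (C17), 7 (C18), 8 (C13), 14 (C14, C8, C9, C10) and 17 (C5, C4, C24). The tert-butyl ester is inert to the radical, DIBAL and PPTS steps, the lactol/enol-ether sequence removes the unspecified C5 configuration, and no later step touches an established centre.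

## Compound list
1 | isoprene | C=CC(C)=C | starting material
2 | methacrolein | C=C(C)C=O | starting material
3 | (R)-1,4-dimethylcyclohex-3-ene-1-carbaldehyde | C[C@]1(C=O)CC=C(C)CC1 | intermediate
4 | (R)-1,4-dimethylcyclohex-3-ene-1-carboxylic acid | C[C@]1(C(=O)O)CC=C(C)CC1 | intermediate
5 | tert-butyl ester of 4 | C[C@]1(C(=O)OC(C)(C)C)CC=C(C)CC1 | intermediate
6 | 3-hydroxy-1,4-dimethylcyclohexane tert-butyl ester | C[C@]1(C(=O)OC(C)(C)C)CC(O)C(C)CC1 | intermediate
7 | 1,4-dimethyl-3-oxocyclohexane tert-butyl ester | C[C@]1(C(=O)OC(C)(C)C)CC(=O)C(C)CC1 | intermediate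
8 | ethyl vinyl ketone | C=CC(=O)CC | starting material
9 | Robinson enone (4a-Me, 7-Me cis) | O=C1C(C)=C2C[C@](C)(C(=O)OC(C)(C)C)CC[C@]2(C)CC1 | intermediate
10 | cis-fused decalone (C18-H cis to Me28) | O=C1C(C)[C@@H]2C[C@](C)(C(=O)OC(C)(C)C)CC[C@]2(C)CC1 | intermediate
11 | 4-bromo-2-methyl-1-butene | C=C(C)CCBr | starting material
12 | D/E-ring ketone with quaternary C13 | C=C(C)CC[C@@]1(C)[C@@H]2C[C@](C)(C(=O)OC(C)(C)C)CC[C@]2(C)CCC1=O | intermediate
13 | C14-methylene diene | C=C(C)CC[C@@]1(C)[C@@H]2C[C@](C)(C(=O)OC(C)(C)C)CC[C@]2(C)CCC1=C | intermediate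
14 | hex-5-enoic acid | C=CCCCC(=O)O | starting material
15 | but-3-en-1-ol | C=CCCO | starting material
16 | but-3-en-1-yl hex-5-enoate | C=CCCCC(=O)OCCC=C | intermediate
17 | but-3-en-1-yl 2-methylenehex-5-enoate | C=CCCC(=C)C(=O)OCCC=C | intermediate
18 | 3-(but-3-enyl)-5,6-dihydro-2H-pyran-2-one | C=CCCC1=CCCOC1=O | intermediate
19 | cascade precursor | O=C1OCCC=C1CC/C=C(\C)CC[C@@]2(C)[C@@H]3C[C@](C)(C(=O)OC(C)(C)C)CC[C@]3(C)CCC2=C | intermediate
20 | pentacyclic δ-lactone (C5 epimeric) | O=C1OCC[C@H]2[C@]3(C)CC[C@@]4(C)[C@@H]5C[C@](C)(C(=O)OC(C)(C)C)CC[C@]5(C)CC[C@]4(C)[C@H]3CCC12 | intermediate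
21 | lactol | OC1OCC[C@H]2[C@]3(C)CC[C@@]4(C)[C@@H]5C[C@](C)(C(=O)OC(C)(C)C)CC[C@]5(C)CC[C@]4(C)[C@H]3CCC12 | intermediate
22 | cyclic enol ether | O1CC[C@H]2[C@]3(C)CC[C@@]4(C)[C@@H]5C[C@](C)(C(=O)OC(C)(C)C)CC[C@]5(C)CC[C@]4(C)[C@H]3CCC2=C1 | intermediate
23 | 2-bromopropionic acid | CC(Br)C(=O)O | starting material
24 | celastolide tert-butyl ester | C[C@H]1C(=O)O[C@@H]2OCC[C@H]3[C@]4(C)CC[C@@]5(C)[C@@H]6C[C@](C)(C(=O)OC(C)(C)C)CC[C@]6(C)CC[C@]5(C)[C@H]4CC[C@]213 | intermediate
25 | celastolide | C[C@H]1C(=O)O[C@@H]2OCC[C@H]3[C@]4(C)CC[C@@]5(C)[C@@H]6C[C@](C)(C(=O)O)CC[C@]6(C)CC[C@]5(C)[C@H]4CC[C@]213 | target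

## Totals
Total steps: 18. Longest linear sequence: 15 (steps 1–9, 13, 14–18).

## Three steps most likely to fail
1. **Step 14 (radical cascade).** The vicinal C13/C14 quaternary centres are hard to form, and premature HAT reduction competes.
   Fallback: build the rings separately. First close ring C by HAT cyclization onto a truncated substrate, with the C9 radical terminated by Co-mediated desaturation. Then close ring B by a second, intramolecular HAT–Giese addition onto the reattached lactone.
2. **Step 17 (radical-polar annulation).** Radical attack at the hindered, fully substituted C5, and acid sensitivity of the enol ether, may give low yield or the wrong C4 epimer.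
   Fallback: use an intramolecular Ueno–Stork closure. Convert 20 to the Δ5(10)-unsaturated lactone (LDA, PhSeCl; H2O2), reduce to the lactol, acylate it with 2-bromopropionyl bromide, and cyclize by 5-exo radical closure with Bu3SnH.
3. **Steps 6–8 (C17, C18 and C13 stereocontrol).** The C17/C20 diastereomer ratio, the cis-hydrogenation and the convex-face alkylation are all substrate-controlled.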